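The runs stem from a simulated flask with constants of no real substance; scatter was added.

At early times the epsilon run, with more starting material at the same loading of free catalyst, gained product faster in percent than the delta run: 15% against 7% at 40.0 s.

all flasks: gas phase 0.39 mM (held); free catalyst 0.47 mol%

| run | starting material | remark | time |
|---|---|---|---|
| delta | 1.3 mM | run made earlier |  |
| epsilon | 3 mM | run made earlier |  |
| flask | 2.0 mM |  | 3.0 min |

| run | time / s | product / % |
|---|---|---|
| delta | 20.0 | 3 |
| delta | 40.0 | 7 |
| delta | 60.0 | 9 |
| delta | 80.0 | 11 |
| delta | 120 | 14 |
| epsilon | 20.0 | 5 |
| epsilon | 40.0 | 15 |
| epsilon | 60.0 | 21 |
| epsilon | 80.0 | 22 |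
| epsilon | 120 | 31 |

(scatter of a reading: 1.5 percentage points)

- the analysis behind the earlier runs scatters by 1.5 percentage points, standard deviation
- at the start none of the gas phase is in solution

- Friday's: doubling the amount of free catalyst, all else as stated
- Saturday's: doubling the transfer coefficient of the gas phase, all else as stated
- Wednesday's: doubling the saturation concentration of gas phase, all else as stated

- how much product there is at 3.0 min, in percent of the starting material charged
- the change that raises the amount of product at 3.0 min, in percent of the starting material charged most ("none" if none brings more than 2 percentage points) (Friday's / Saturday's / Wednesday's / none)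
- amount of product at 3.0 min, in percent of the starting material charged, after Saturday's

Both runs then bent. From 60.0 s to 120 s delta gained about half of its earlier gain and epsilon about half, with 69.0% of epsilon's starting material unturned. So I read the bend as loss of free catalyst (catalyst deactivation), not shortage of starting material.

I assumed that making product is first order in starting material, and that it and losing catalyst are both first order in free catalyst and run on the same gas. Per unit of starting material their quotient then holds neither time nor gas, and I froze it. That gives one dimensionless number, the reach N: the negative logarithm of the fraction of starting material left once the catalyst is lost, equal to g·c(free catalyst charged). The last readings gave 24.7 mM⁻¹ in delta and 26.3 mM⁻¹ in epsilon, so I took g = 25.5 mM⁻¹, the reach per concentration of free catalyst charged.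

Delta's g put epsilon at 29.4% against a reading of 31%, with a scatter of 1.5 percentage points, so one number spanned both runs. But N has no clock: read at 120 s, it counts the catalyst as lost by then, so my figure may lie low.

For the flask N = 0.240, which means 21.3%. Friday's doubles N and gives 38.1%, while Saturday's and Wednesday's leave N where it was.

The forecast, unlike my reckoning, stood at 25%, with Wednesday's best and 27% after Saturday's: “Doubling transfer only trims the small lag”.

The flask gave 21.4%; Friday's raised it by 17 points, and after Saturday's it stood at 21.5%.

    starting material + dissolved gas + free catalyst → free catalyst + product (k = 1.64 × 10⁶ M⁻² s⁻¹)
    gas phase ⇌ dissolved gas, rate k2*(csat - [dissolved gas]) (kL = 0.103 s⁻¹)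
    dissolved gas + free catalyst → spent catalyst (k = 62.6 M⁻¹ s⁻¹)

At 3.00 min the flask held 98.0% of its catalyst as spent catalyst, with 78.6% of its starting material remaining. In the neighbour charged with 8.0 mM of starting material at the same loading, 79.4% of the catalyst was spent at 3.00 min, so g gives 53.3% of product, and that neighbour's product stood at 54.3%.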